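**Plan**
- The target is an all-E ε,ε-carotenol (carotenoid numbering, ring A unprimed, ring B primed). Ring A (6S) and ring B (3'S,6'S, hydroxyl trans to the chain) each hang from C6 or C6' on a disubstituted double bond, C7=C8 and C7'=C8', and C8 to C8' between them is the symmetrical C20 heptaene of crocetindialdehyde.
- Retrosynthesis: the O–Si bond is cut first, then both C7=C8 and C7'=C8', which gives the C20 dial (electrophilic at C8 and C8') and two C10 ring sulfones (nucleophilic at C7 and C7'). The dial is cut at C11=C12 and C11'=C12' into a C10 dial and two C5 phosphonates.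
- Forward: C10 + 2 C5 gives the C20 dial. Geranic acid is cyclised (the only ring-forming step), resolved and reduced to (S)-α-cyclogeraniol, which is turned into the ring A sulfone and, after C3' oxidation, reduction and silylation, into the ring B sulfone.
- The chain is joined in one flask: the ring B sulfone onto an excess of dial, then the ring A sulfone; desilylation ends the route.
- Stereochemistry: C6 and C6' come from one resolution of α-cyclogeranic acid; C3' comes from hydride delivery controlled by the ring; the E-alkenes come from the olefinations and crystallisation.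

Key step: step 17

Assumption: the enantiomer of 1-phenylethylamine in step 5 is the one whose less soluble salt is that of the (S)-acid (a first crystallisation shows the pairing); 1 and 2 are bought, and geranic acid 6 may be the commercial 2E/2Z mixture because both isomers give the same cation.

**Route**

Step 1
Reactants: 1 (2E,4E,6E)-2,7-dimethylocta-2,4,6-trienedial; 2 ethyl (2E)-4-(diethoxyphosphoryl)-2-methylbut-2-enoate
Product: 3 diethyl crocetinate, diethyl (all-E)-2,6,11,15-tetramethylhexadeca-2,4,6,8,10,12,14-heptaenedioate
Conditions: 2 (2.4 equiv), NaOEt (2.3 equiv), EtOH–THF, 0 °C; then 1, 0 °C to rt, dark; recrystallisation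
Reagents that add atoms: none
Why: Twofold Horner–Wadsworth–Emmons olefination in which the ester-stabilised allylic phosphonate anion reacts at the carbon next to phosphorus with each formyl group to give E-alkenes, and the sparingly soluble all-E diester should be freed of minor Z isomers by crystallisation.

Step 2
Reactants: 3 diethyl crocetinate
Product: 4 crocetindiol, (all-E)-2,6,11,15-tetramethylhexadeca-2,4,6,8,10,12,14-heptaene-1,16-diol
Conditions: i-Bu2AlH (5 equiv), CH2Cl2, −40 to 0 °C, dark; aq. potassium sodium tartrate
Reagents that add atoms: none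
Why: Ester-to-alcohol reduction by the aluminium hydride, which attacks the conjugated ester carbonyls 1,2 and leaves the polyene untouched.

Step 3
Reactants: 4 crocetindiol
Product: 5 crocetindialdehyde, (all-E)-2,6,11,15-tetramethylhexadeca-2,4,6,8,10,12,14-heptaenedial
Conditions: activated MnO2 (20 equiv), CH2Cl2, rt, dark
Reagents that add atoms: none
Why: MnO2 oxidation of primary allylic alcohols stops at the enal and does not disturb the E double bonds.

Step 4
Reactants: 6 geranic acid
Product: 7 rac-α-cyclogeranic acid, 2,6,6-trimethylcyclohex-2-ene-1-carboxylic acid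
Conditions: 85% H3PO4, toluene, 90 °C; recrystallisation (hexane)
Reagents that add atoms: none
Why: Acid-mediated cation–olefin cyclisation in which protonation of the 6,7-double bond gives a tertiary cation that is captured by C2 of the unsaturated acid to close the six-membered ring, proton loss from the ring CH2 gives the non-conjugated α-isomer, and the new stereocentre at the carboxyl-bearing carbon forms without control, as the racemate.

Step 5
Reactants: 7 rac-α-cyclogeranic acid; 8 1-phenylethylamine (the enantiomer that crystallises with the (S)-acid)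
Product: 9 1-phenylethylammonium (S)-2,6,6-trimethylcyclohex-2-ene-1-carboxylate
Conditions: 8 (1.0 equiv), acetone, reflux to 5 °C; recrystallisation to constant rotation
Reagents that add atoms: none
Why: Classical resolution through diastereomeric salts, whose different solubility should leave the salt of the (S)-acid after repeated crystallisation, so that the configuration of C6 and C6' of the target is selected here.

Step 6
Reactants: 9 the resolved salt
Product: 10 (S)-α-cyclogeranic acid, (1S)-2,6,6-trimethylcyclohex-2-ene-1-carboxylic acid
Conditions: 1 M HCl, Et2O, 0 °C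
Reagents that add atoms: none
Why: Acid–base liberation in which cold dilute HCl protonates the carboxylate into the ether layer while the amine stays in water, conditions too mild to move the ring double bond or to enolise the acid.

Step 7
Reactants: 10 (S)-α-cyclogeranic acid
Product: 11 (S)-α-cyclogeraniol, [(1S)-2,6,6-trimethylcyclohex-2-en-1-yl]methanol
Conditions: LiAlH4 (2 equiv), THF, 0 °C to reflux; H2O, aq. NaOH
Reagents that add atoms: none
Why: Hydride reduction of a carboxylic acid to the primary alcohol, in which the lithium carboxylate formed first cannot enolise, so the allylic stereocentre is retained.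

Step 8
Reactants: 11 (S)-α-cyclogeraniol; 12 1-phenyl-1H-tetrazole-5-thiol
Product: 13 1-phenyl-5-({[(1S)-2,6,6-trimethylcyclohex-2-en-1-yl]methyl}sulfanyl)-1H-tetrazole
Conditions: 12 (1.4 equiv), PPh3 (1.5 equiv), DIAD (1.5 equiv), THF, 0 °C to rt
Reagents that add atoms: none
Why: Mitsunobu thioetherification in which the acidic thiol protonates the betaine and its thiolate displaces the oxyphosphonium group at the primary carbon by SN2, a step that does not involve the neighbouring stereocentre.

Step 9
Reactants: 13 the ring A sulfide
Product: 14 ring A sulfone, 1-phenyl-5-({[(1S)-2,6,6-trimethylcyclohex-2-en-1-yl]methyl}sulfonyl)-1H-tetrazole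
Conditions: (NH4)6Mo7O24·4H2O (10 mol %), 30% H2O2 (6 equiv), EtOH, 0 °C to rt
Reagents that add atoms: hydrogen peroxide, OO
Why: Peroxomolybdate-catalysed oxidation of sulfide to sulfone through the sulfoxide, which should be much faster at sulfur than epoxidation of the hindered trisubstituted ring alkene.

Step 10
Reactants: 11 (S)-α-cyclogeraniol
Product: 15 [(1S)-2,6,6-trimethylcyclohex-2-en-1-yl]methyl 2,2-dimethylpropanoate
Conditions: t-BuCOCl (1.3 equiv), pyridine, DMAP (cat.), CH2Cl2, 0 °C to rt
Reagents that add atoms: pivaloyl chloride, CC(C)(C)C(=O)Cl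
Why: Esterification through the acylpyridinium ion, with the pivalate chosen because it carries no oxidisable C–H bond on the acyl side and resists LiBH(s-Bu)3 at −78 °C.

Step 11
Reactants: 15 the pivalate
Product: 16 [(1S)-2,6,6-trimethyl-4-oxocyclohex-2-en-1-yl]methyl 2,2-dimethylpropanoate
Conditions: Rh2(C6H10NO)4 (dirhodium tetracaprolactamate, 1 mol %), t-BuOOH (5 equiv), K2CO3 (0.5 equiv), CH2Cl2, rt
Reagents that add atoms: tert-butyl hydroperoxide, CC(C)(C)OO
Why: Catalytic allylic C–H oxidation by a tert-butylperoxyl radical chain, in which hydrogen is taken from the ring CH2 at C3' (the only unhindered secondary allylic position), the allyl radical is trapped as the C3' peroxide and this collapses to the conjugated enone, while the tertiary C6'–H, shielded by the quaternary carbon and the acyloxymethyl arm, should be left alone so that its configuration is kept.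

Step 12
Reactants: 16 the enone
Product: 17 [(1S,4S)-4-hydroxy-2,6,6-trimethylcyclohex-2-en-1-yl]methyl 2,2-dimethylpropanoate (3',6'-trans)
Conditions: LiBH(s-Bu)3 (1.2 equiv), THF, −78 °C; aq. NH4Cl; chromatography (removal of the C3' epimer)
Reagents that add atoms: none
Why: 1,2-Reduction of a β,β-disubstituted enone under steric approach control, in which the acyloxymethyl arm at C6' should sit pseudoaxial to escape allylic 1,2-strain with the C5' methyl, the axial C1' methyl then lies on the other face, and the bulky hydride enters anti to that methyl so that the new hydroxyl comes out pseudoaxial and trans to the C6' arm (3'S).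

Step 13
Reactants: 17 the trans allylic alcohol
Product: 18 [(1S,4S)-4-(tert-butyldimethylsilyloxy)-2,6,6-trimethylcyclohex-2-en-1-yl]methyl 2,2-dimethylpropanoate
Conditions: TBSCl (1.5 equiv), imidazole (3 equiv), DMF, rt
Reagents that add atoms: tert-butyldimethylsilyl chloride, CC(C)(C)[Si](C)(C)Cl
Why: Silyl ether formation through the silylimidazolium species, which leaves the C3' configuration untouched because the C–O bond is not broken.

Step 14
Reactants: 18 the silyl ether pivalate
Product: 19 [(1S,4S)-4-(tert-butyldimethylsilyloxy)-2,6,6-trimethylcyclohex-2-en-1-yl]methanol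
Conditions: i-Bu2AlH (2.5 equiv), CH2Cl2, −78 °C; aq. potassium sodium tartrate
Reagents that add atoms: none
Why: Reductive cleavage of the ester by the aluminium hydride at low temperature, which frees the primary alcohol and leaves the silyl ether and the alkene intact.

Step 15
Reactants: 19 the silyloxy alcohol; 12 1-phenyl-1H-tetrazole-5-thiol
Product: 20 5-({[(1S,4S)-4-(tert-butyldimethylsilyloxy)-2,6,6-trimethylcyclohex-2-en-1-yl]methyl}sulfanyl)-1-phenyl-1H-tetrazole
Conditions: 12 (1.4 equiv), PPh3 (1.5 equiv), DIAD (1.5 equiv), THF, 0 °C to rt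
Reagents that add atoms: none
Why: Mitsunobu thioetherification at the primary carbinol by SN2, as in step 8, which the silyl ether and both stereocentres should survive unchanged.

Step 16
Reactants: 20 the ring B sulfide
Product: 21 ring B sulfone, 5-({[(1S,4S)-4-(tert-butyldimethylsilyloxy)-2,6,6-trimethylcyclohex-2-en-1-yl]methyl}sulfonyl)-1-phenyl-1H-tetrazole
Conditions: (NH4)6Mo7O24·4H2O (10 mol %), 30% H2O2 (6 equiv), EtOH, 0 °C to rt
Reagents that add atoms: hydrogen peroxide, OO
Why: Peroxomolybdate-catalysed sulfide-to-sulfone oxidation as in step 9, mild enough for the secondary silyl ether and slower still at a ring alkene that now carries an allylic silyloxy group.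

Step 17
Reactants: 5 crocetindialdehyde; 21 ring B sulfone; 14 ring A sulfone
Product: 23 (all-E)-(3'S,6S,6'S)-3'-(tert-butyldimethylsilyloxy)-ε,ε-carotene, via ring B C30 apo-aldehyde 22 (not isolated)
Conditions: 21 (1.0 equiv), KN(SiMe3)2 (0.95 equiv), THF, −78 °C; slow cannulation into 5 (1.5 equiv), THF–DMF 4:1, −60 to −20 °C; recool to −78 °C; anion from 14 (2.5 equiv) and KN(SiMe3)2 (2.4 equiv), THF, −78 °C to rt; aq. NH4Cl; Ar, dark; SiO2
Reagents that add atoms: none
Why: Each potassiated phenyltetrazolyl sulfone adds through its exocyclic carbanion (C7' of ring B first, then C7 of ring A) to a formyl carbon of the C20 dial, the alkoxide attacks C5 of the tetrazole (Smiles rearrangement) and the sulfinate so formed loses SO2 and 1-phenyltetrazol-5-olate, which creates first the C7'=C8' and then the C7=C8 double bond; the closest known reaction is the Julia–Kocienski olefination of polyenals, run here twice in one flask as a C10 + C20 + C10 assembly. No ring closes and no stereocentre is formed; the three existing ones should survive because the carbanions sit on the CH2 groups and not on C6 or C6', and because the amide base is always the limiting partner of its sulfone, so that no free base meets the doubly allylic C6–H bonds of the products or the vinylogously acidic methyl groups of 5. The selectivity needed is one olefination per formyl group with two different sulfones: the costly ring B anion is added slowly to an excess of dissolved 5, whose second formyl group is also less electrophilic once the first has become an alkene, and the cheap ring A anion, used in excess, then converts 22 into 23 and sweeps the surplus dial into non-polar (6S,6'S)-ε,ε-carotene, which should elute ahead of 23. E geometry at the two new disubstituted alkenes is expected from the potassium counter-ion, the polar medium and the branched ring carbon next to each carbanion.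

Step 18
Reactants: 23 the silyl ether
Product: 24 the target, (all-E)-(3'S,6S,6'S)-ε,ε-caroten-3'-ol in the numbering used here
Conditions: Bu4NF (3 equiv), AcOH (3 equiv), THF, 0 °C to rt, dark; crystallisation from hot heptane–EtOH under Ar
Reagents that add atoms: none
Why: Fluoride-induced silyl ether cleavage driven by the Si–F bond, buffered with acetic acid so that neither the allylic C3' alcohol ionises nor the doubly allylic C6 and C6' hydrogens are removed, with the hot crystallisation allowing any sterically hindered 7Z or 7'Z bond to revert to E.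

**Compound list**

1 | (2E,4E,6E)-2,7-dimethylocta-2,4,6-trienedial | O=C/C(C)=C/C=C/C=C(C)/C=O | starting material
2 | ethyl (2E)-4-(diethoxyphosphoryl)-2-methylbut-2-enoate | CCOC(=O)/C(C)=C/CP(=O)(OCC)OCC | starting material
3 | diethyl crocetinate (all-E) | CCOC(=O)/C(C)=C/C=C/C(C)=C/C=C/C=C(C)/C=C/C=C(C)/C(=O)OCC | intermediate
4 | crocetindiol (all-E) | OC/C(C)=C/C=C/C(C)=C/C=C/C=C(C)/C=C/C=C(C)/CO | intermediate
5 | crocetindialdehyde (all-E C20 dial, C8 to C8') | O=C/C(C)=C/C=C/C(C)=C/C=C/C=C(C)/C=C/C=C(C)/C=O | intermediate
6 | geranic acid | CC(C)=CCC/C(C)=C/C(=O)O | starting material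
7 | rac-α-cyclogeranic acid | CC1=CCCC(C)(C)C1C(=O)O | intermediate
8 | 1-phenylethylamine (one enantiomer; hand of the amine not drawn here or in 9) | CC(N)c1ccccc1 | starting material
9 | 1-phenylethylammonium (S)-2,6,6-trimethylcyclohex-2-ene-1-carboxylate | CC1=CCCC(C)(C)[C@@H]1C(=O)[O-].CC([NH3+])c1ccccc1 | intermediate
10 | (S)-α-cyclogeranic acid | CC1=CCCC(C)(C)[C@@H]1C(=O)O | intermediate
11 | (S)-α-cyclogeraniol | CC1=CCCC(C)(C)[C@@H]1CO | intermediate
12 | 1-phenyl-1H-tetrazole-5-thiol | Sc1nnnn1-c1ccccc1 | starting material
13 | 1-phenyl-5-({[(1S)-2,6,6-trimethylcyclohex-2-en-1-yl]methyl}sulfanyl)-1H-tetrazole | CC1=CCCC(C)(C)[C@@H]1CSc1nnnn1-c1ccccc1 | intermediate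
14 | ring A sulfone, 1-phenyl-5-({[(1S)-2,6,6-trimethylcyclohex-2-en-1-yl]methyl}sulfonyl)-1H-tetrazole | CC1=CCCC(C)(C)[C@@H]1CS(=O)(=O)c1nnnn1-c1ccccc1 | intermediate
15 | [(1S)-2,6,6-trimethylcyclohex-2-en-1-yl]methyl 2,2-dimethylpropanoate | CC1=CCCC(C)(C)[C@@H]1COC(=O)C(C)(C)C | intermediate
16 | [(1S)-2,6,6-trimethyl-4-oxocyclohex-2-en-1-yl]methyl 2,2-dimethylpropanoate | CC1=CC(=O)CC(C)(C)[C@@H]1COC(=O)C(C)(C)C | intermediate
17 | [(1S,4S)-4-hydroxy-2,6,6-trimethylcyclohex-2-en-1-yl]methyl 2,2-dimethylpropanoate | CC1=C[C@@H](O)CC(C)(C)[C@@H]1COC(=O)C(C)(C)C | intermediate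
18 | [(1S,4S)-4-(tert-butyldimethylsilyloxy)-2,6,6-trimethylcyclohex-2-en-1-yl]methyl 2,2-dimethylpropanoate | CC1=C[C@@H](O[Si](C)(C)C(C)(C)C)CC(C)(C)[C@@H]1COC(=O)C(C)(C)C | intermediate
19 | [(1S,4S)-4-(tert-butyldimethylsilyloxy)-2,6,6-trimethylcyclohex-2-en-1-yl]methanol | CC1=C[C@@H](O[Si](C)(C)C(C)(C)C)CC(C)(C)[C@@H]1CO | intermediate
20 | 5-({[(1S,4S)-4-(tert-butyldimethylsilyloxy)-2,6,6-trimethylcyclohex-2-en-1-yl]methyl}sulfanyl)-1-phenyl-1H-tetrazole | CC1=C[C@@H](O[Si](C)(C)C(C)(C)C)CC(C)(C)[C@@H]1CSc1nnnn1-c1ccccc1 | intermediate
21 | ring B sulfone, 5-({[(1S,4S)-4-(tert-butyldimethylsilyloxy)-2,6,6-trimethylcyclohex-2-en-1-yl]methyl}sulfonyl)-1-phenyl-1H-tetrazole | CC1=C[C@@H](O[Si](C)(C)C(C)(C)C)CC(C)(C)[C@@H]1CS(=O)(=O)c1nnnn1-c1ccccc1 | intermediate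
22 | ring B C30 apo-aldehyde, all-E polyenal made of ring B (3'S,6'S, silyl ether), C7' to C9 of the chain and the formyl carbon C8 | O=C/C(C)=C/C=C/C(C)=C/C=C/C=C(C)/C=C/C=C(C)/C=C/[C@@H]1C(C)=C[C@@H](O[Si](C)(C)C(C)(C)C)CC1(C)C | intermediate
23 | (all-E)-(3'S,6S,6'S)-3'-(tert-butyldimethylsilyloxy)-ε,ε-carotene | CC1=CCCC(C)(C)[C@@H]1/C=C/C(C)=C/C=C/C(C)=C/C=C/C=C(C)/C=C/C=C(C)/C=C/[C@@H]1C(C)=C[C@@H](O[Si](C)(C)C(C)(C)C)CC1(C)C | intermediate
24 | (all-E)-(3'S,6S,6'S)-ε,ε-caroten-3'-ol, CNP0153224.1 | CC1=CCCC(C)(C)[C@@H]1/C=C/C(C)=C/C=C/C(C)=C/C=C/C=C(C)/C=C/C=C(C)/C=C/[C@@H]1C(C)=C[C@@H](O)CC1(C)C | target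

**Count**
Total steps: 18. Longest linear sequence: 13 steps (4, 5, 6, 7, 10, 11, 12, 13, 14, 15, 16, 17, 18).

**Steps most likely to fail**

Step 17. What may go wrong is a loss of mono-selectivity in the first stage: the second formyl group of 22 competes with 5 for the ring B anion, and the sweep by the ring A anion is then incomplete, so that 23 is contaminated with symmetrical C40 products. The fallback sets out from 5 and 21 and runs the two olefinations as separate operations. The anion of 21 is added to three equivalents of 5, 22 is isolated by chromatography with recovery of the surplus dial, and purified 22 is then treated with 1.3 equivalents of the anion of 14, which returns to the route at 23. This adds no compound to the route (F0).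

Step 12. What may go wrong is poor facial selectivity of hydride delivery, so that the 3',6'-cis alcohol predominates. The fallback sets out from 16 and takes the cis epimer on purpose. Luche reduction (NaBH4, CeCl3·7H2O, MeOH, −78 °C), in which the small hydride attacks axially, should give [(1S,4R)-4-hydroxy-2,6,6-trimethylcyclohex-2-en-1-yl]methyl 2,2-dimethylpropanoate F1. Mitsunobu inversion with 4-nitrobenzoic acid (PPh3, DIAD, toluene, 0 °C to rt) then gives [(1S,4S)-2,6,6-trimethyl-4-(4-nitrobenzoyloxy)cyclohex-2-en-1-yl]methyl 2,2-dimethylpropanoate F2. Selective methanolysis of the activated benzoate (K2CO3, MeOH, 0 °C), which the pivalate should outlast, returns to the route at 17.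

Step 11. What may go wrong is leakage of the radical oxidation to the tertiary C5' peroxide, or stalling and over-oxidation, so that little enone is obtained. The fallback sets out from 15 and reaches the same oxidation level in two polar steps. Wohl–Ziegler bromination (N-bromosuccinimide, dibenzoyl peroxide cat., PhCF3, 80 °C) should give [(1S)-4-bromo-2,6,6-trimethylcyclohex-2-en-1-yl]methyl 2,2-dimethylpropanoate F3 as a mixture of C3' epimers. Kornblum-type oxidation of this allylic bromide with trimethylamine N-oxide (DMSO, rt) returns to the route at 16.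

**Further compounds**
F0 | step 17 | none | none
F1 | step 12 | [(1S,4R)-4-hydroxy-2,6,6-trimethylcyclohex-2-en-1-yl]methyl 2,2-dimethylpropanoate | CC1=C[C@H](O)CC(C)(C)[C@@H]1COC(=O)C(C)(C)C
F2 | step 12 | [(1S,4S)-2,6,6-trimethyl-4-(4-nitrobenzoyloxy)cyclohex-2-en-1-yl]methyl 2,2-dimethylpropanoate | CC1=C[C@@H](OC(=O)c2ccc(cc2)[N+](=O)[O-])CC(C)(C)[C@@H]1COC(=O)C(C)(C)C
F3 | step 11 | [(1S)-4-bromo-2,6,6-trimethylcyclohex-2-en-1-yl]methyl 2,2-dimethylpropanoate (both epimers at the bromine-bearing carbon) | CC1=CC(Br)CC(C)(C)[C@@H]1COC(=O)C(C)(C)C
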